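## The problem

The target **35** is a trans-fused decalin (ring A: C1–C5, C10; ring B: C5–C10) with five contiguous stereocentres (C4, C5, C6, C9, C10), two of them quaternary (C4, C10). It also carries an exocyclic C8=C17 alkene and a five-carbon chain on C9 that ends in an (E)-trisubstituted enal. The quaternary C10 is the natural control element. Once its methyl group (C20) defines the β-face, C5–H can be set α through a neighbouring carbonyl, a C9 enolate is alkylated on the α-face, a C6 ketone is reduced from the α-face, and an electrophile enters C4 from the α-face. Only C10 needs absolute control. Unusually for this skeleton, the C9 chain is α, trans to C20 (9β-H); this is the product of kinetic attack, not of equilibration, so the C8 carbonyl must be removed before C9 can epimerise. The 6β-benzoate is axial and syn to both C19 and C20. It can only arise from α-face hydride delivery to a C6 ketone followed by late acylation, and it would not survive hydrides, enolates or hot alkali. The enal, the 8(17)-alkene (which can move into the ring or into conjugation with a C6 ketone) and the neopentyl C18 alcohol (which must be told apart from the C6 hydroxyl) confine the last steps to mild reagents. The enabling feature is ring B: C6, C8 and C9 carry oxygen, or carbon derivable from oxygen, around the methyl-bearing C10, just as the two carbonyls, the methoxy carbon and the methyl carbon are placed in 2-methoxy-6-methyl-1,4-benzoquinone **2**. Its C5=C10 alkene can accept a four-carbon diene that supplies C1–C4 and leaves a carbonyl at C3, next to the future quaternary C4.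

## Retrosynthesis

**35 ⇐ 34 ⇐ 33 (C18–O ether and C6–O ester).** The last bonds made are the two C–O bonds that tell the hydroxyls apart. Removing the benzoate before the ether in the retrosynthesis means that the hindered axial hydroxyl of **33** is acylated while it is the only free hydroxyl. Selective benzoylation of a 6,18-diol would instead favour the primary oxygen. The forward steps must acylate a hydroxyl flanked by C19 and C20 and then cleave the ether oxidatively without touching benzoate or enal.

**33 ⇐ 32 ⇐ 31 ⇐ 30 (C6–H and the oxidation level of C15).** The 6β-oxygen cannot be introduced by substitution, because the β-face of C6 is closed by two syn-axial methyl groups. It must come from α-face hydride addition to ketone **31**. The same hydride takes the enoate to allylic alcohol **32**, which MnO2 returns to the enal. Ketone **31** comes from the easily reached equatorial 6α-alcohol **30**. The demand is that the 6-ketone is never allowed to enolise toward C7.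

**30 ⇐ 29 ⇐ 28 (C13=C14).** The enoate is cut by Horner–Wadsworth–Emmons logic to methyl ketone **29**, masked until then as dioxolane **28**. Attaching the whole chain at C9 would need a homoallylic electrophile, which eliminates under enolate conditions. The dioxolane is inert to every reagent used between steps 12 and 20. The cost is that E/Z control is left to the olefination.

**28 ⇐ 26 ⇐ 24 (oxygen at C3 and the C1=C2 bond added back).** Both are remnants of the carbonyl that activates C4. The precursor is not simpler in atoms, but C4 becomes the α′-carbon of an enone. The forward steps need a conjugate reduction that spares the 8(17)-alkene and the PMB ether, and then a deoxygenation.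

**24 ⇐ 23 (C7–H).** The homoallylic 6α-alcohol is traced to vinyl oxirane **23**. The oxirane stores the C6 oxygen and keeps ring B free of acidic hydrogens while C4 is built. The forward reaction must deliver hydride to C7, not to C17.

**23 ⇐ 22 ⇐ 21 ⇐ 20 ⇐ 19 (C4–C18 and C4–C19).** Both bonds are α′-alkylations of enone **21**, in which C4 is the only enolisable carbon. The oxygenated carbon is introduced second so that it ends on the α-face. Building the quaternary C4 before the ring would put two substituents on the diene terminus and cripple the cycloaddition. Enone **21** comes from silyl ether **19** by deprotection and allylic oxidation.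

**19 ⇐ 18 (C8=C17).** Carbonyl methylenation directly after C9 is set ends the epimerisability of C9. It has to be non-basic.

**18 ⇐ 15 + 17 (C9–C11).** This is enolate alkylation of epoxy ketone **15** with iodide **17**. C7 is blocked, and the C10 methyl sends the electrophile to the α-face, which is exactly the 9β-H arrangement of **35**. Routes that deliver hydrogen to C9 (protonation or hydrogenation) would give the other epimer. The precursor lacks six carbons and one stereocentre.

**15 ⇐ 14 ⇐ 13 ⇐ 12 ⇐ 10 (oxirane, and redistribution of the ring-B oxygens).** Enone **13** is the transposed enone of enedione **10** (reduce, ionise at C6, hydrolyse at C8, via triol **11**), less the C9 oxygen. Here the quinone pattern pays off. The methoxy carbon becomes the C8 carbonyl, the C6=C7 bond blocks C7 and later returns oxygen to C6, and C9 is freed for alkylation. C3 is reduced on the way and held as silyl ether **14**, so that ring A stays silent while ring B is worked.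

**10 ⇐ 9 ⇐ 7 (C5–H; enone unveiled).** The cis fusion is the inevitable outcome of the cycloaddition. It is corrected in **9**, the one intermediate in which C5 is α to a ketone and nothing else is at risk. The enone of **9** arises from the amino silyl enol ether **7** via β-amino ketone **8**.

**7 ⇐ 6 + 2 (C4–C5 and C1–C10; ring A).** Cutting these two bonds removes ring A and three stereocentres and leaves an achiral quinone and a diene that carries its own chiral controller. Compared with an annulation onto a preformed ring B, this cut delivers the quaternary C10 together with every ring-B oxygen. The forward reaction has to choose the methyl-bearing alkene, the right orientation and one face.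

**6 ⇐ 5 ⇐ 3 + 4; 2 ⇐ 1; 17 ⇐ 16.** Diene **6** comes from enol silylation of vinylogous amide **5**, made from amine **3** and methoxy enone **4**. Quinone **2** comes from para-oxidation of phenol **1**. Iodide **17** comes from bromide **16** by halide exchange.

## Roads not taken

Alternative 1: The cut goes through ring A at C3–C4 and C5–C10, and ring B closes at the same time.
- **Forward key step:** trienyl butenolide **A1** carries a dithiane at C8 and the diene C10=C1–C2=C3. On heating, the diene adds to the lactone alkene C4=C5 and gives tricyclic lactone **A2**.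
- **Merits:** one step forms both rings and both quaternary carbons. The C4 carbonyl carbon lands on the α-face, as C18 requires. C6–O and a masked C8 ketone are already present. Ring A arrives with no oxygen at C3, so nothing has to be deleted there. In this respect it is clearly shorter than the chosen plan, which spends nine steps on C4 and on removing the C3 oxygen.
- **Weak points:**
  - The diene terminus C10 is fully substituted and must carry its methyl group on the inside, and the dienophile is an α-methyl butenolide. Two quaternary centres flanking C5 are therefore made thermally, probably at temperatures where a cis-methyl diene undergoes 1,5-hydrogen shift.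
  - As drawn, **A2** is cis-fused with the C6 oxygen α. C6 must be oxidised, C5 epimerised and C6 reduced again, as in the chosen plan.
  - The absolute configuration rests on the single carbinol centre of **A1**, which needs its own asymmetric step.
  - After C8 is unmasked, enolisation toward C9 competes with C7, where a β-oxygen at C6 invites elimination.
- **Comparison:** against the shorter ring-A chemistry, the chosen plan sets an intermolecular cycloaddition between two simple, highly reactive partners, absolute control in that same step, and the C6=C7 enone that makes C9 the only enolisable carbon.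

Alternative 2: Only the C10–C20 bond is cut; the methyl group is traced to a cyclopropane across C5–C10.
- **Forward key step:** the zinc carbenoid from ZnEt2 and CH2I2 is delivered by the 6β-hydroxyl of octalinol **A3** to its tetrasubstituted C5=C10 alkene and gives cyclopropane **A4**. Reductive opening of the C5–C20 bond through a C6 ketone would later release the methyl group and set C5–H.
- **Merits:** hydroxyl-directed Simmons–Smith cyclopropanation is among the most dependable ways to place carbon on a hindered alkene face. The directing group is an oxygen the target needs, in exactly this configuration. Neither C3 nor C9 carries surplus oxygen. In facial certainty at C10 it is at least as good as the chosen plan.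
- **Weak points:**
  - The step forms one skeletal bond and no ring. The decalin, the quaternary C4 and the C6 carbinol of **A3** must all be made in enantiopure form beforehand.
  - **A4** has no functional group at C8 or C9, and a C6 ketone activates only C5 and C7. The methylene group and the chain would need a separate entry.
  - The alkene is flanked by the quaternary C4.
- **Comparison:** against the cleaner stereocontrol, the chosen plan sets a key step that builds ring A and leaves oxygen on every ring-B carbon that needs it.

Alternative 3: Ring B is cut at C5–C10 and C8–C9, and ring A closes with it.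
- **Forward key step:** heating dienyl butenolide **A5** joins its 2-siloxy diene (C5=C6–C7=C8) to the β-methyl butenolide alkene C9=C10 and gives tricyclic lactone **A6**.
- **Merits:** the tether forms the C9–C11 bond on the α-face, so the most delicate stereocentre of this target is fixed by the cycloaddition and not by a kinetic alkylation. C6 emerges as a silyl enol ether, at the ketone level needed for α-face reduction and for C5 epimerisation (**A6** is cis-fused as drawn). C17 is already on C8, and C4 arrives complete. On C9 and C6 this road is better than the chosen one, which must re-oxidise C6 and rely on kinetic control at C9.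
- **Weak points:**
  - The new C5–C10 bond joins a neopentyl diene terminus to the β,β-disubstituted carbon of a poor dienophile.
  - **A5** is a long chain with two separate stereocentres (quaternary C4 and the C1 carbinol) to be made first.
  - The C1 oxygen must be deleted, C11 arrives as a carboxyl carbon that must be reduced and extended by four carbons, and the C8 substituent must be eliminated toward C17 only.
- **Comparison:** against these advantages, the chosen plan sets four-step access to the bicycle from a phenol and a C4 ketone, and a cycloaddition whose partners are matched electronically instead of being forced together by a tether.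

Key step: step 4

Remarks before the steps:
- **Numbering.** All bicyclic compounds carry labdane numbers: ring A is C1–C5 and C10, ring B is C5–C10, C17 is on C8, C18 is the 4α-carbon, C19 the 4β-methyl, C20 the 10-methyl, and the chain is C11–C16. α is the face opposite C20.
- **Assumption on the chemistry.** The pyrrolidine is taken to shield one diene face. The enantiomer of the amine that leads to the 10β-methyl adduct **7** is chosen by trial.
- **Transient centres.** The carbinol configurations at C3 (**11**–**20**) and at C6 and C9 (**11**, **12**), and the oxirane configuration (**15**–**23**), are drawn as expected; all are erased later.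

## Steps

Step 1
Reactants: 1 2-methoxy-6-methylphenol
Product: 2 2-methoxy-6-methyl-1,4-benzoquinone
Conditions: Co(salen) (5 mol %), O2 (1 atm), DMF, rt
Reagents that add atoms: dioxygen, O=O
Why: Co(salen)-catalysed aerobic oxidation of a 2,6-disubstituted phenol proceeds through the phenoxyl radical and para-oxygenation; both ortho positions are blocked, so only the 1,4-quinone can form.

Step 2
Reactants: 3 trans-2,5-diphenylpyrrolidine (enantiomer selected for the 10β-methyl adduct of step 4); 4 (E)-4-methoxybut-3-en-2-one
Product: 5 (E)-4-(trans-2,5-diphenylpyrrolidin-1-yl)but-3-en-2-one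
Conditions: MeOH, rt; concentrate
Reagents that add atoms: none
Why: Addition–elimination of the secondary amine at the β-carbon of the β-methoxy enone (vinylogous transamidation); the conjugated E vinylogous amide is the thermodynamic product and methanol is the only by-product.

Step 3
Reactants: 5 (E)-4-(trans-2,5-diphenylpyrrolidin-1-yl)but-3-en-2-one
Product: 6 (E)-1-(trans-2,5-diphenylpyrrolidin-1-yl)-3-(tert-butyldimethylsilyloxy)buta-1,3-diene
Conditions: KN(SiMe3)2, THF, −78 °C; TBSCl, −78 °C → rt
Reagents that add atoms: tert-butyldimethylsilyl chloride, CC(C)(C)[Si](C)(C)Cl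
Why: Kinetic deprotonation of the methyl ketone and O-silylation of the cross-conjugated enolate (silyl enol ether formation) gives the 1-amino-3-siloxy diene; the E amino-alkene is retained.

Step 4
Reactants: 6 (E)-1-(trans-2,5-diphenylpyrrolidin-1-yl)-3-(tert-butyldimethylsilyloxy)buta-1,3-diene; 2 2-methoxy-6-methyl-1,4-benzoquinone
Product: 7 cis-fused adduct: 1α-(trans-2,5-diphenylpyrrolidin-1-yl)-3-(tert-butyldimethylsilyloxy)-8-methoxy-10β-methyl-5βH-bicyclic 2,7-diene-6,9-dione
Conditions: toluene, −40 °C → rt
Reagents that add atoms: none
Why: A concerted but strongly asynchronous [4+2] cycloaddition (Diels–Alder reaction), closest in type to additions of 1-amino-3-siloxy dienes to α-substituted enals and enones that create quaternary centres. Ring A is closed as a six-membered ring by intermolecular [4+2] annulation: the nucleophilic CH2 terminus of 6 bonds first to C5 and the amino-bearing terminus then closes onto C10. Site selectivity comes from the methoxy group, which turns C7=C8 into a vinylogous ester and leaves the methyl-bearing C5=C10 alkene as the reactive dienophile. Orientation comes from the C9 carbonyl, the stronger acceptor because the C6 carbonyl belongs to the vinylogous ester, so C5 (β to C9) is the electrophilic carbon. C10 is set absolutely by the C2-symmetric diphenylpyrrolidine, which presents a phenyl group over the same diene face in either N–C rotamer; C5 follows from suprafacial addition to the ring alkene (5β-H, cis to C20); C1 follows from the endo transition state (amine α) and is lost in step 5. The step thus needs site, regio-, endo and facial selectivity, secured in that order by the methoxy group, the C9 carbonyl, secondary overlap with the enedione and the auxiliary.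

Step 5
Reactants: 7 cis-fused amino silyl enol ether adduct
Product: 9 cis-enetrione: 8-methoxy-10β-methyl-5βH-bicyclic 1,7-diene-3,6,9-trione, via β-amino ketone 8 (not isolated)
Conditions: 0.1 M aq. HCl, THF, 0 °C; then aq. NaHCO3
Reagents that add atoms: none
Why: Acid hydrolysis of the silyl enol ether gives β-amino ketone 8, which loses the protonated amine by β-elimination to the C1=C2 enone; the vinylogous ester survives brief cold dilute acid and the auxiliary is recovered from the aqueous phase.

Step 6
Reactants: 9 cis-enetrione (5β-H)
Product: 10 trans-enetrione: 8-methoxy-10β-methyl-5αH-bicyclic 1,7-diene-3,6,9-trione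
Conditions: DBU (0.2 equiv), CH2Cl2, rt
Reagents that add atoms: none
Why: Base-mediated epimerisation through the C5(6) enolate of the C6 ketone; with C1–C3 and C6–C9 trigonal, the axial C20 meets only one syn-axial hydrogen in the trans isomer, which should therefore be favoured as in related angular-methyl quinone adducts. C10 is quaternary and cannot change.

Step 7
Reactants: 10 trans-enetrione
Product: 12 3β,9β-dihydroxy-10β-methyl-5αH-bicyclic 1,6-dien-8-one, via enol ether triol 11 (not isolated)
Conditions: LiAlH4, THF, −78 → 0 °C; then 1 M aq. HCl, THF, 0 °C → rt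
Reagents that add atoms: water, O
Why: Hydride 1,2-reduction of all three carbonyls, then a Stork–Danheiser-type transposition: acid ionises the C6 carbinol through the C7=C8 enol ether and water returns at C8, giving the C6=C7–C8 enone. The C9 carbinol and the allylic C3 carbinol remain; their configuration is immaterial.

Step 8
Reactants: 12 3β,9β-dihydroxy dienone
Product: 13 3β-hydroxy-10β-methyl-5αH-bicyclic 1,6-dien-8-one
Conditions: SmI2 (2.5 equiv), THF/MeOH, −78 °C
Reagents that add atoms: none
Why: SmI2 reduction of an α-hydroxy ketone: the ketyl expels the C9 oxygen and the samarium dienolate is protonated at C9 by methanol. The allylic alcohol and the enone double bond are not touched at −78 °C.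

Step 9
Reactants: 13 3β-hydroxy dienone
Product: 14 3β-(tert-butyldimethylsilyloxy)-10β-methyl-5αH-bicyclic 1,6-dien-8-one
Conditions: TBSCl, imidazole, DMF, rt
Reagents that add atoms: tert-butyldimethylsilyl chloride, CC(C)(C)[Si](C)(C)Cl
Why: Standard silylation of the only hydroxyl; it masks C3 so that ring B can be treated with base and with a titanium alkylidene.

Step 10
Reactants: 14 silyl ether dienone
Product: 15 6α,7α-epoxy-3β-(tert-butyldimethylsilyloxy)-10β-methyl-5αH-bicyclic 1-en-8-one
Conditions: 30% H2O2, NaOH (cat.), MeOH, 0 °C
Reagents that add atoms: hydrogen peroxide, OO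
Why: Weitz–Scheffer nucleophilic epoxidation of the enone; hydroperoxide adds to C6 on the α-face, away from the syn-axial C20, and the isolated C1=C2 alkene is inert. The oxirane blocks C7 and stores the C6 oxygen.

Step 11
Reactants: 16 2-(2-bromoethyl)-2-methyl-1,3-dioxolane
Product: 17 2-(2-iodoethyl)-2-methyl-1,3-dioxolane
Conditions: NaI, acetone, reflux
Reagents that add atoms: sodium iodide, [Na+].[I-]
Why: Finkelstein halide exchange driven by precipitation of NaBr; it gives the more reactive primary iodide.

Step 12
Reactants: 15 epoxy ketone; 17 2-(2-iodoethyl)-2-methyl-1,3-dioxolane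
Product: 18 6α,7α-epoxy-9α-[2-(2-methyl-1,3-dioxolan-2-yl)ethyl]-3β-(tert-butyldimethylsilyloxy)-10β-methyl-5αH,9βH-bicyclic 1-en-8-one
Conditions: LiN(i-Pr)2, THF, −78 °C; DMPU, 17, −78 → −20 °C; cold NH4Cl quench
Reagents that add atoms: none
Why: Kinetic lithium enolate alkylation: only C9 can be deprotonated because C7 is an oxirane carbon, and the iodide approaches anti to the adjacent axial C20, placing the chain α (9β-H). The cold quench avoids equilibration to the 9-epimer.

Step 13
Reactants: 18 9α-alkylated epoxy ketone
Product: 19 6α,7α-epoxy-8(17)-methylene compound (3β-silyl ether, 9α-chain as in 18)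
Conditions: Cp2TiMe2 (3 equiv), toluene/THF, 65 °C
Reagents that add atoms: dimethyltitanocene, C[Ti](C)(C1C=CC=C1)C1C=CC=C1
Why: Petasis methylenation: thermally generated Cp2Ti=CH2 olefinates hindered, enolisable ketones under non-basic conditions, so C9 keeps its configuration; oxirane, dioxolane and silyl ether are tolerated. After this step C9 is no longer α to a carbonyl.

Step 14
Reactants: 19 vinyl oxirane silyl ether
Product: 20 6α,7α-epoxy-8(17)-methylene-1-en-3β-ol (9α-chain as in 18)
Conditions: Bu4NF, THF, 0 °C → rt
Reagents that add atoms: none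
Why: Fluoride cleavage of the silyl ether; nothing else in 19 responds to fluoride.

Step 15
Reactants: 20 allylic alcohol
Product: 21 6α,7α-epoxy-8(17)-methylene-1-en-3-one (9α-chain as in 18)
Conditions: MnO2, CH2Cl2, rt
Reagents that add atoms: none
Why: MnO2 oxidises the allylic alcohol to the C1=C2–C3 enone; no other oxidisable alcohol is present.

Step 16
Reactants: 21 enone
Product: 22 4α-methyl-6α,7α-epoxy-8(17)-methylene-1-en-3-one
Conditions: LiN(i-Pr)2, THF, −78 °C; MeI
Reagents that add atoms: iodomethane, CI
Why: α′-Alkylation of a cross-conjugated lithium enolate: C4 is the only enolisable position (C10 is quaternary, so there is no γ-hydrogen) and methyl iodide enters anti to C20. The C4 epimer would serve equally, since C4 is made planar again in step 17.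

Step 17
Reactants: 22 4α-methyl enone
Product: 23 4β-methyl-4α-[(4-methoxybenzyloxy)methyl]-6α,7α-epoxy-8(17)-methylene-1-en-3-one (9α-chain as in 18)
Conditions: LiN(i-Pr)2, THF, −78 → −40 °C; PMBOCH2Cl
Reagents that add atoms: 4-methoxybenzyl chloromethyl ether, COc1ccc(COCCl)cc1
Why: Second α′-enolate alkylation, now creating the quaternary C4: the chloromethyl ether attacks the tetrasubstituted enolate on the α-face because the β-face is screened by the syn-axial C20, so the oxygenated C18 ends α and the methyl C19 β. The order of the two alkylations is what fixes C4.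

Step 18
Reactants: 23 vinyl oxirane enone
Product: 24 6α-hydroxy-4β-methyl-4α-[(4-methoxybenzyloxy)methyl]-8(17)-methylene-1-en-3-one (9α-chain as in 18)
Conditions: Pd2(dba)3·CHCl3 (2.5 mol %), n-Bu3P, HCO2H, Et3N, dioxane, rt
Reagents that add atoms: none
Why: Formate hydrogenolysis of an alkenyl oxirane catalysed by zerovalent palladium: ionisation of the allylic C7–O bond gives a π-allyl complex, and hydride passes from Pd–H to the more substituted terminus C7, keeping the terminal C8=C17 alkene and leaving the 6α-alcohol. Enone, PMB ether and dioxolane are inert.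

Step 19
Reactants: 24 6α-hydroxy enone
Product: 26 6α-hydroxy-4β-methyl-4α-[(4-methoxybenzyloxy)methyl]-8(17)-methylene-3-ketone (ring A saturated), via silyl enol ether 25 (not isolated)
Conditions: [(Ph3P)CuH]6 (5 mol %), (EtO)2MeSiH, toluene, rt; then aq. NH4F
Reagents that add atoms: none
Why: Copper hydride conjugate reduction is chemoselective for the enone over the 1,1-disubstituted alkene and, unlike dissolving metal, spares the PMB ether. Hydrolysis of silyl enol ether 25 on work-up gives the saturated ketone.

Step 20
Reactants: 26 saturated 3-ketone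
Product: 28 13,13-ethylenedioxy-18-(4-methoxybenzyloxy)-14,15-dinor-9βH-labd-8(17)-en-6α-ol, via hydrazone 27 (not isolated)
Conditions: N2H4·H2O, KOH, diethylene glycol, 130 → 200 °C
Reagents that add atoms: none
Why: Wolff–Kishner reduction (Huang-Minlon conditions): C4 carries no hydrogen and no α-leaving group, so neither elimination nor retro-aldol cleavage can intervene. Dioxolane, PMB ether, alkene and the free alcohol are stable to hot alkali.

Step 21
Reactants: 28 dioxolane
Product: 29 6α-hydroxy-18-(4-methoxybenzyloxy)-14,15-dinor-9βH-labd-8(17)-en-13-one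
Conditions: PPTS, acetone/H2O, 50 °C
Reagents that add atoms: water, O
Why: Mild acid-catalysed hydrolysis of the dioxolane; pyridinium tosylate is too weak to move the exocyclic alkene or to cleave the PMB ether.

Step 22
Reactants: 29 methyl ketone
Product: 30 ethyl (13E)-6α-hydroxy-18-(4-methoxybenzyloxy)-9βH-labda-8(17),13-dien-15-oate
Conditions: (EtO)2P(O)CH2CO2Et, NaH, THF, 0 °C → reflux
Reagents that add atoms: triethyl phosphonoacetate, CCOC(=O)CP(=O)(OCC)OCC
Why: Horner–Wadsworth–Emmons olefination of the methyl ketone; the stabilised phosphonate favours the (E)-trisubstituted enoate and the minor Z isomer is removed by chromatography. The hindered C6 alkoxide is a spectator.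

Step 23
Reactants: 30 6α-hydroxy enoate
Product: 31 ethyl (13E)-18-(4-methoxybenzyloxy)-6-oxo-9βH-labda-8(17),13-dien-15-oate
Conditions: Dess–Martin periodinane, NaHCO3, CH2Cl2, 0 °C
Reagents that add atoms: none
Why: Dess–Martin oxidation under buffered, non-enolising conditions gives the C6 ketone without moving the β,γ-alkene into conjugation; the product is used at once.

Step 24
Reactants: 31 6-keto enoate
Product: 32 (13E)-18-(4-methoxybenzyloxy)-9βH-labda-8(17),13-diene-6β,15-diol
Conditions: i-Bu2AlH (5 equiv), CH2Cl2, −78 °C; aq. potassium sodium tartrate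
Reagents that add atoms: none
Why: i-Bu2AlH reduces the enoate to the allylic alcohol and the ketone to the axial 6β-alcohol, because hydride can reach C6 only from the α-face (C19 and C20 are syn-axial on the β-face). This sets the last stereocentre.

Step 25
Reactants: 32 6β,15-diol
Product: 33 (13E)-6β-hydroxy-18-(4-methoxybenzyloxy)-9βH-labda-8(17),13-dien-15-al
Conditions: MnO2, CH2Cl2, rt
Reagents that add atoms: none
Why: MnO2 is selective for the allylic primary alcohol; the hindered saturated C6 alcohol is untouched and the E geometry is kept.

Step 26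
Reactants: 33 6β-hydroxy enal
Product: 34 (13E)-6β-benzoyloxy-18-(4-methoxybenzyloxy)-9βH-labda-8(17),13-dien-15-al
Conditions: BzCl, DMAP, pyridine, 60 °C
Reagents that add atoms: benzoyl chloride, O=C(Cl)c1ccccc1
Why: DMAP-catalysed acylation through the N-benzoylpyridinium ion, heated because the hydroxyl is axial between C19 and C20. It is the only free hydroxyl, and the enal is inert to acyl transfer.

Step 27
Reactants: 34 benzoate PMB ether
Product: 35 (13E)-6β-benzoyloxy-18-hydroxy-9βH-labda-8(17),13-dien-15-al, (4R,5R,6R,9R,10R)
Conditions: DDQ, CH2Cl2/pH 7 buffer, 0 °C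
Reagents that add atoms: none
Why: Oxidative cleavage of the PMB ether by DDQ (hydride abstraction, then hydrolysis of the oxocarbenium ion) under buffered conditions leaves benzoate, enal and alkenes untouched and releases the C18 alcohol.

## Compound list

1 | 2-methoxy-6-methylphenol | COc1cccc(C)c1O | starting material
2 | 2-methoxy-6-methyl-1,4-benzoquinone | COC1=CC(=O)C=C(C)C1=O | intermediate
3 | trans-2,5-diphenylpyrrolidine (one enantiomer; configuration of the auxiliary not encoded in the SMILES of 3 and 5–8) | N1C(c2ccccc2)CCC1c1ccccc1 | starting material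
4 | (E)-4-methoxybut-3-en-2-one | CO/C=C/C(C)=O | starting material
5 | (E)-4-(trans-2,5-diphenylpyrrolidin-1-yl)but-3-en-2-one | CC(=O)/C=C/N1C(c2ccccc2)CCC1c1ccccc1 | intermediate
6 | (E)-1-(trans-2,5-diphenylpyrrolidin-1-yl)-3-(tert-butyldimethylsilyloxy)buta-1,3-diene | C=C(O[Si](C)(C)C(C)(C)C)/C=C/N1C(c2ccccc2)CCC1c1ccccc1 | intermediate
7 | cis-fused adduct: 1α-(diphenylpyrrolidinyl)-3-silyloxy-8-methoxy-10β-methyl-5βH-2,7-diene-6,9-dione | O=C1C=C(OC)C(=O)[C@@]2(C)[C@@H](N3C(c4ccccc4)CCC3c3ccccc3)C=C(O[Si](C)(C)C(C)(C)C)C[C@@H]12 | intermediate
8 | β-amino ketone: 1α-(diphenylpyrrolidinyl)-8-methoxy-10β-methyl-5βH-7-ene-3,6,9-trione | COC1=CC(=O)[C@@H]2CC(=O)C[C@H](N3C(c4ccccc4)CCC3c3ccccc3)[C@]2(C)C1=O | intermediate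
9 | cis-enetrione: 8-methoxy-10β-methyl-5βH-1,7-diene-3,6,9-trione | COC1=CC(=O)[C@@H]2CC(=O)C=C[C@]2(C)C1=O | intermediate
10 | trans-enetrione: 8-methoxy-10β-methyl-5αH-1,7-diene-3,6,9-trione | COC1=CC(=O)[C@H]2CC(=O)C=C[C@]2(C)C1=O | intermediate
11 | enol ether triol: 8-methoxy-10β-methyl-5αH-1,7-diene-3β,6β,9β-triol | COC1=C[C@@H](O)[C@H]2C[C@@H](O)C=C[C@]2(C)[C@H]1O | intermediate
12 | 3β,9β-dihydroxy-10β-methyl-5αH-1,6-dien-8-one | O=C1C=C[C@H]2C[C@@H](O)C=C[C@]2(C)[C@H]1O | intermediate
13 | 3β-hydroxy-10β-methyl-5αH-1,6-dien-8-one | O=C1C=C[C@H]2C[C@@H](O)C=C[C@]2(C)C1 | intermediate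
14 | 3β-(tert-butyldimethylsilyloxy)-10β-methyl-5αH-1,6-dien-8-one | O=C1C=C[C@H]2C[C@@H](O[Si](C)(C)C(C)(C)C)C=C[C@]2(C)C1 | intermediate
15 | 6α,7α-epoxy-3β-silyloxy-10β-methyl-5αH-1-en-8-one | O=C1[C@@H]3O[C@@H]3[C@H]2C[C@@H](O[Si](C)(C)C(C)(C)C)C=C[C@]2(C)C1 | intermediate
16 | 2-(2-bromoethyl)-2-methyl-1,3-dioxolane | CC1(CCBr)OCCO1 | starting material
17 | 2-(2-iodoethyl)-2-methyl-1,3-dioxolane | CC1(CCI)OCCO1 | intermediate
18 | 9α-[2-(2-methyl-1,3-dioxolan-2-yl)ethyl]-6α,7α-epoxy-3β-silyloxy-1-en-8-one (9β-H) | O=C1[C@@H]3O[C@@H]3[C@H]2C[C@@H](O[Si](C)(C)C(C)(C)C)C=C[C@]2(C)[C@@H]1CCC1(C)OCCO1 | intermediate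
19 | 8(17)-methylene vinyl oxirane, 3β-silyl ether | C=C1[C@@H]3O[C@@H]3[C@H]2C[C@@H](O[Si](C)(C)C(C)(C)C)C=C[C@]2(C)[C@@H]1CCC1(C)OCCO1 | intermediate
20 | 8(17)-methylene vinyl oxirane, 1-en-3β-ol | C=C1[C@@H]3O[C@@H]3[C@H]2C[C@@H](O)C=C[C@]2(C)[C@@H]1CCC1(C)OCCO1 | intermediate
21 | 8(17)-methylene vinyl oxirane, 1-en-3-one | C=C1[C@@H]3O[C@@H]3[C@H]2CC(=O)C=C[C@]2(C)[C@@H]1CCC1(C)OCCO1 | intermediate
22 | 4α-methyl vinyl oxirane enone | C=C1[C@@H]3O[C@@H]3[C@H]2[C@H](C)C(=O)C=C[C@]2(C)[C@@H]1CCC1(C)OCCO1 | intermediate
23 | 4β-methyl-4α-(PMB-oxymethyl) vinyl oxirane enone | C=C1[C@@H]3O[C@@H]3[C@H]2[C@](C)(COCc4ccc(OC)cc4)C(=O)C=C[C@]2(C)[C@@H]1CCC1(C)OCCO1 | intermediate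
24 | 6α-hydroxy-4β-methyl-4α-(PMB-oxymethyl)-8(17)-methylene-1-en-3-one | C=C1C[C@H](O)[C@H]2[C@](C)(COCc3ccc(OC)cc3)C(=O)C=C[C@]2(C)[C@@H]1CCC1(C)OCCO1 | intermediate
25 | C2=C3 diethoxy(methyl)silyl enol ether of 26 | C=C1C[C@H](O)[C@H]2[C@](C)(COCc3ccc(OC)cc3)C(O[Si](C)(OCC)OCC)=CC[C@]2(C)[C@@H]1CCC1(C)OCCO1 | intermediate
26 | 6α-hydroxy-4β-methyl-4α-(PMB-oxymethyl)-8(17)-methylene-3-ketone | C=C1C[C@H](O)[C@H]2[C@](C)(COCc3ccc(OC)cc3)C(=O)CC[C@]2(C)[C@@H]1CCC1(C)OCCO1 | intermediate
27 | C3 hydrazone of 26 | C=C1C[C@H](O)[C@H]2[C@](C)(COCc3ccc(OC)cc3)C(=NN)CC[C@]2(C)[C@@H]1CCC1(C)OCCO1 | intermediate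
28 | 13,13-ethylenedioxy-18-(4-methoxybenzyloxy)-14,15-dinor-9βH-labd-8(17)-en-6α-ol | C=C1C[C@H](O)[C@H]2[C@](C)(COCc3ccc(OC)cc3)CCC[C@]2(C)[C@@H]1CCC1(C)OCCO1 | intermediate
29 | 6α-hydroxy-18-(4-methoxybenzyloxy)-14,15-dinor-9βH-labd-8(17)-en-13-one | C=C1C[C@H](O)[C@H]2[C@](C)(COCc3ccc(OC)cc3)CCC[C@]2(C)[C@@H]1CCC(C)=O | intermediate
30 | ethyl (13E)-6α-hydroxy-18-(4-methoxybenzyloxy)-9βH-labda-8(17),13-dien-15-oate | C=C1C[C@H](O)[C@H]2[C@](C)(COCc3ccc(OC)cc3)CCC[C@]2(C)[C@@H]1CC/C(C)=C/C(=O)OCC | intermediate
31 | ethyl (13E)-18-(4-methoxybenzyloxy)-6-oxo-9βH-labda-8(17),13-dien-15-oate | C=C1CC(=O)[C@H]2[C@](C)(COCc3ccc(OC)cc3)CCC[C@]2(C)[C@@H]1CC/C(C)=C/C(=O)OCC | intermediate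
32 | (13E)-18-(4-methoxybenzyloxy)-9βH-labda-8(17),13-diene-6β,15-diol | C=C1C[C@@H](O)[C@H]2[C@](C)(COCc3ccc(OC)cc3)CCC[C@]2(C)[C@@H]1CC/C(C)=C/CO | intermediate
33 | (13E)-6β-hydroxy-18-(4-methoxybenzyloxy)-9βH-labda-8(17),13-dien-15-al | C=C1C[C@@H](O)[C@H]2[C@](C)(COCc3ccc(OC)cc3)CCC[C@]2(C)[C@@H]1CC/C(C)=C/C=O | intermediate
34 | (13E)-6β-benzoyloxy-18-(4-methoxybenzyloxy)-9βH-labda-8(17),13-dien-15-al | C=C1C[C@@H](OC(=O)c3ccccc3)[C@H]2[C@](C)(COCc3ccc(OC)cc3)CCC[C@]2(C)[C@@H]1CC/C(C)=C/C=O | intermediate
35 | (13E)-6β-benzoyloxy-18-hydroxy-9βH-labda-8(17),13-dien-15-al, (4R,5R,6R,9R,10R) | C=C1C[C@@H](OC(=O)c2ccccc2)[C@H]2[C@](C)(CO)CCC[C@]2(C)[C@@H]1CC/C(C)=C/C=O | target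

## Step count and risks

Total step count: 27. Longest linear sequence: 25 steps (steps 2–10 and 12–27, from **3** and **4** to **35**).

Least certain steps:

**Step 4 (key step).**
- *What may go wrong:* electron transfer or conjugate addition between the very electron-rich amino diene and the quinone instead of cycloaddition; erosion of facial selectivity, because the bond to C10 forms late and far from the auxiliary.
- *Fallback:* move the chirality from the diene to a catalyst. Quinone **2** is combined with (E)-1-methoxy-3-(trimethylsilyloxy)buta-1,3-diene in the presence of a chiral oxazaborolidinium triflimide (CH2Cl2, −78 °C). This gives the 1α-methoxy silyl enol ether adduct F1. Brief dilute HCl converts F1, with loss of methanol and silanol, into cis-enetrione **9**, where the route is rejoined.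

**Step 6.**
- *What may go wrong:* incomplete equilibration, an equilibrium that does not sufficiently favour the trans isomer, or base-induced degradation of the enedione.
- *Fallback:* replace equilibration by kinetic protonation. Compound **9** is converted with Me3SiOTf and Et3N into the bis(trimethylsilyl) dienol ether F2, in which C5 is trigonal. Hydrolysis with cold dilute acid should deliver the proton to C5 from the α-face, opposite the adjacent C20, and give **10**.

**Step 12.**
- *What may go wrong:* slow substitution at the neopentyl enolate carbon, leaving room for elimination of HI from the iodide, for proton transfer (C9 epimerisation, double alkylation) and for O-alkylation.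
- *Fallback:* form the C9–C11 bond by conjugate addition. The lithium enolate of **15** is added to 3-(trimethylsilyl)but-3-en-2-one to give the α-silyl diketone F3. Protodesilylation with KF in methanol gives the 9α-(3-oxobutyl) epoxy ketone F4. Selective dioxolane formation at the unhindered methyl ketone (ethylene glycol, PPTS, benzene) returns to **18**.

**Step 18.**
- *What may go wrong:* hydride transfer to C17 instead of C7 (giving the endocyclic alkene), or β-hydride elimination of the alkoxide to a ketone or dienol.
- *Fallback:* open the oxirane while C8 is still a carbonyl, where the regiochemistry is unambiguous. The sequence sets out from **18** and rejoins at **24**: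
  1. SmI2 (THF/MeOH, −78 °C) opens **18** to the 6α-hydroxy ketone F5.
  2. Excess Cp2TiMe2 gives the 6α-hydroxy 8(17)-alkene F6.
  3. Bu4NF gives the 3β,6α-diol F7.
  4. MnO2 oxidises only the allylic alcohol and gives the 6α-hydroxy enone F8.
  5. LiN(i-Pr)2 (2 equiv) and MeI give the 4α-methyl compound F9.
  6. LiN(i-Pr)2 (2 equiv) and one equivalent of the chloromethyl ether give **24**; the hindered lithium alkoxide is expected to be much less nucleophilic than the enolate carbon.

**Step 20.**
- *What may go wrong:* incomplete hydrazone formation at the ketone next to the quaternary C4; migration of the exocyclic alkene in hot alkali.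
- *Fallback:* a hydride route at low temperature. Compound **26** is condensed with tosylhydrazide to the tosylhydrazone F10. Reduction with catecholborane followed by NaOAc, with loss of sulfinate and N2, gives **28**.

**Step 26.**
- *What may go wrong:* failure of acyl transfer to the doubly shielded axial hydroxyl, or degradation of the enal under forcing conditions.
- *Fallback:* acylate the alkoxide before the enal exists. The sequence sets out from diol **32** and rejoins at **34**:
  1. TBSCl and imidazole silylate only the primary allylic hydroxyl and give the 15-silyl ether F11.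
  2. KN(SiMe3)2 and then BzCl give the 6β-benzoate F12.
  3. HF·pyridine gives the 15-alcohol F13.
  4. MnO2 gives **34**.

## Further compounds

F1 | step 4 | 1α-methoxy-3-(trimethylsilyloxy)-8-methoxy-10β-methyl-5βH-2,7-diene-6,9-dione (cis adduct) | COC1=CC(=O)[C@@H]2CC(O[Si](C)(C)C)=C[C@H](OC)[C@]2(C)C1=O
F2 | step 6 | 3,6-bis(trimethylsilyloxy)-8-methoxy-10β-methyl-1,3,5,7-tetraen-9-one | COC1=CC(O[Si](C)(C)C)=C2C=C(O[Si](C)(C)C)C=C[C@]2(C)C1=O
F3 | step 12 | 9α-[3-oxo-2-(trimethylsilyl)butyl]-6α,7α-epoxy-3β-silyloxy-1-en-8-one | O=C1[C@@H]3O[C@@H]3[C@H]2C[C@@H](O[Si](C)(C)C(C)(C)C)C=C[C@]2(C)[C@@H]1CC([Si](C)(C)C)C(C)=O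
F4 | step 12 | 9α-(3-oxobutyl)-6α,7α-epoxy-3β-silyloxy-1-en-8-one | O=C1[C@@H]3O[C@@H]3[C@H]2C[C@@H](O[Si](C)(C)C(C)(C)C)C=C[C@]2(C)[C@@H]1CCC(C)=O
F5 | step 18 | 6α-hydroxy-9α-[2-(2-methyl-1,3-dioxolan-2-yl)ethyl]-3β-silyloxy-1-en-8-one | O=C1C[C@H](O)[C@H]2C[C@@H](O[Si](C)(C)C(C)(C)C)C=C[C@]2(C)[C@@H]1CCC1(C)OCCO1
F6 | step 18 | 6α-hydroxy-8(17)-methylene 3β-silyl ether | C=C1C[C@H](O)[C@H]2C[C@@H](O[Si](C)(C)C(C)(C)C)C=C[C@]2(C)[C@@H]1CCC1(C)OCCO1
F7 | step 18 | 8(17)-methylene-1-ene-3β,6α-diol | C=C1C[C@H](O)[C@H]2C[C@@H](O)C=C[C@]2(C)[C@@H]1CCC1(C)OCCO1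
F8 | step 18 | 6α-hydroxy-8(17)-methylene-1-en-3-one | C=C1C[C@H](O)[C@H]2CC(=O)C=C[C@]2(C)[C@@H]1CCC1(C)OCCO1
F9 | step 18 | 6α-hydroxy-4α-methyl-8(17)-methylene-1-en-3-one | C=C1C[C@H](O)[C@H]2[C@H](C)C(=O)C=C[C@]2(C)[C@@H]1CCC1(C)OCCO1
F10 | step 20 | C3 tosylhydrazone of 26 | C=C1C[C@H](O)[C@H]2[C@](C)(COCc3ccc(OC)cc3)C(=NNS(=O)(=O)c3ccc(C)cc3)CC[C@]2(C)[C@@H]1CCC1(C)OCCO1
F11 | step 26 | (13E)-15-(tert-butyldimethylsilyloxy)-18-(4-methoxybenzyloxy)-9βH-labda-8(17),13-dien-6β-ol | C=C1C[C@@H](O)[C@H]2[C@](C)(COCc3ccc(OC)cc3)CCC[C@]2(C)[C@@H]1CC/C(C)=C/CO[Si](C)(C)C(C)(C)C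
F12 | step 26 | (13E)-6β-benzoyloxy-15-(tert-butyldimethylsilyloxy)-18-(4-methoxybenzyloxy)-9βH-labda-8(17),13-diene | C=C1C[C@@H](OC(=O)c3ccccc3)[C@H]2[C@](C)(COCc3ccc(OC)cc3)CCC[C@]2(C)[C@@H]1CC/C(C)=C/CO[Si](C)(C)C(C)(C)C
F13 | step 26 | (13E)-6β-benzoyloxy-18-(4-methoxybenzyloxy)-9βH-labda-8(17),13-dien-15-ol | C=C1C[C@@H](OC(=O)c3ccccc3)[C@H]2[C@](C)(COCc3ccc(OC)cc3)CCC[C@]2(C)[C@@H]1CC/C(C)=C/CO
A1 | alternative 1 | trienyl butenolide with C8 dithiane (cycloaddition precursor) | C=C/C=C(C)/CC1(SCCCS1)C[C@@H]1OC(=O)C(C)=C1
A2 | alternative 1 | tricyclic lactone adduct | S1CCCSC12C[C@@H]3OC(=O)[C@]4(C)CC=C[C@](C)(C2)[C@H]34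
A3 | alternative 2 | 5(10)-octalin-6β-ol with 4-methyl and 4-silyloxymethyl groups | C1C[C@@H](O)C2=C(CCC[C@@]2(C)CO[Si](C)(C)C(C)(C)C)C1
A4 | alternative 2 | 5,10-methano decalin 6β-ol | C1C[C@@H](O)[C@]2(C3)[C@](C)(CO[Si](C)(C)C(C)(C)C)CCC[C@]23C1
A5 | alternative 3 | β-methyl butenolide tethered to a 2-siloxy diene (cycloaddition precursor) | O=C1O[C@@H](CC[C@@](C)(CO[Si](C)(C)C(C)(C)C)/C=C(O[Si](C)(C)C(C)(C)C)/C=C/COCc2ccc(OC)cc2)C(C)=C1
A6 | alternative 3 | tricyclic lactone silyl enol ether adduct | O=C1O[C@H]2CC[C@@](C)(CO[Si](C)(C)C(C)(C)C)[C@H]3C(O[Si](C)(C)C(C)(C)C)=C[C@@H](COCc4ccc(OC)cc4)[C@@H]1[C@@]23C
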